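**Retrosynthetic overview**

1. Target 17 ⇐ fluoride desilylation of silyl peroxide 16 ⇐ cobalt-catalysed Markovnikov hydroperoxysilylation of the isopropenyl group of oxepine 15; the peroxide enters as O2 on a tertiary radical next to the finished stereocentre.
2. 15 ⇐ key step: enantioselective palladium-catalysed [5+2] heteroannulation of isoprene (14) with 3-iodoflavone 13. One operation makes the C-3–CH2 bond and the aryl O-2′–CH bond, closes the oxepine, brings in all five side-chain carbons and sets the only stereocentre.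
3. Enabling feature: in 13 the 2′-OH of ring B and the carbon–iodine bond at C-3 of ring C sit cis on the C-2=C-3 double bond of the pyranone. O-2′, C-2′, C-1′, C-2 and C-3 (five of the seven oxepine atoms, four of them sp2) are therefore in place, and the diene only supplies CH2–CH.
4. 13 ⇐ C-3 lithiation/iodination, ether cleavage and 4′-O-silylation of flavone 9 ⇐ Suzuki coupling of 6-bromoflavone 7 with 8 ⇐ chalcone route from acetophenone 3 and aldehyde 4; 3 ⇐ ortho-acylation of the symmetric phenol 1, which fixes bromine (later the alkenyl group) at C-6.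
5. Ring order: rings A and B are bought, ring C (pyranone) is formed in step 3, the oxepine in step 8.

Key step: step 8

Assumption: 4-bromo-3,5-dimethoxyphenol (1) and the pinacol boronate 8 are taken as catalogue compounds; each is otherwise one operation from 2-bromo-1,3-dimethoxybenzene (C–H borylation/oxidation) or 3-methylbut-1-yne (hydroboration with pinacolborane).

Naming: "oxepinoflavone" below means a flavone whose C-3 and O-2′ are joined by C-1″H2–C-2″H (seven-membered ring); flavone locants are kept.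

**Route**

Step 1
Reactants: 1 4-bromo-3,5-dimethoxyphenol
Product: 3 1-(3-bromo-6-hydroxy-2,4-dimethoxyphenyl)ethan-1-one, via 4-bromo-3,5-dimethoxyphenyl acetate 2 (not isolated)
Conditions: Ac2O, BF3·OEt2, 90 °C; then MeOH/H2O, 60 °C
Reagents that add atoms: acetic anhydride CC(=O)OC(C)=O
Why: O-Acetylation followed by boron trifluoride-mediated Fries rearrangement (Friedel–Crafts ortho-acylation) can only reach the two equivalent positions ortho to the hydroxyl group, so a single acetophenone should form in which bromine stands para to the free OH.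

Step 2
Reactants: 3 1-(3-bromo-6-hydroxy-2,4-dimethoxyphenyl)ethan-1-one; 4 2,4-bis(benzyloxy)benzaldehyde
Product: 5 (E)-3-[2,4-bis(benzyloxy)phenyl]-1-(3-bromo-6-hydroxy-2,4-dimethoxyphenyl)prop-2-en-1-one
Conditions: KOH (50% in H2O), EtOH, rt
Reagents that add atoms: none
Why: Claisen–Schmidt aldol condensation of the methyl ketone with a non-enolisable aldehyde should give the E-enone by loss of water.

Step 3
Reactants: 5 (E)-3-[2,4-bis(benzyloxy)phenyl]-1-(3-bromo-6-hydroxy-2,4-dimethoxyphenyl)prop-2-en-1-one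
Product: 7 2-[2,4-bis(benzyloxy)phenyl]-6-bromo-5,7-dimethoxy-4H-chromen-4-one, via flavanone 6 (not isolated)
Conditions: I2 (10 mol %), DMSO, 130 °C
Reagents that add atoms: none
Why: Oxidative cyclisation of a 2′-hydroxychalcone (oxa-Michael closure, then iodine-mediated dehydrogenation with DMSO as terminal oxidant) forms ring C through the only free hydroxyl group, which places bromine at C-6 between the 5- and 7-methoxy groups.

Step 4
Reactants: 7 2-[2,4-bis(benzyloxy)phenyl]-6-bromo-5,7-dimethoxy-4H-chromen-4-one; 8 4,4,5,5-tetramethyl-2-[(E)-3-methylbut-1-en-1-yl]-1,3,2-dioxaborolane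
Product: 9 2-[2,4-bis(benzyloxy)phenyl]-5,7-dimethoxy-6-[(E)-3-methylbut-1-en-1-yl]-4H-chromen-4-one
Conditions: Pd(OAc)2 (5 mol %), SPhos (10 mol %), K3PO4, toluene/H2O (10:1), 90 °C
Reagents that add atoms: none
Why: Suzuki–Miyaura coupling with a dialkylbiarylphosphine suited to the doubly ortho-substituted, electron-rich aryl bromide should transfer the alkenyl group with retention of its E geometry.

Step 5
Reactants: 9 2-[2,4-bis(benzyloxy)phenyl]-5,7-dimethoxy-6-[(E)-3-methylbut-1-en-1-yl]-4H-chromen-4-one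
Product: 11 2-[2,4-bis(benzyloxy)phenyl]-3-iodo-5,7-dimethoxy-6-[(E)-3-methylbut-1-en-1-yl]-4H-chromen-4-one, via 3-lithioflavone 10 (not isolated)
Conditions: LDA (1.3 equiv), THF, −78 °C; then I2 (1.5 equiv), THF, −78 to −40 °C; aq. Na2S2O3
Reagents that add atoms: iodine [I][I]
Why: Deprotonation of the vinylic C-3–H of a fully protected flavone by lithium diisopropylamide and iodinolysis of the vinyllithium (deprotonative metalation/iodination) puts iodine on C-3 only, where electrophilic iodination would attack C-8 of ring A.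

Step 6
Reactants: 11 2-[2,4-bis(benzyloxy)phenyl]-3-iodo-5,7-dimethoxy-6-[(E)-3-methylbut-1-en-1-yl]-4H-chromen-4-one
Product: 12 2-(2,4-dihydroxyphenyl)-5-hydroxy-3-iodo-7-methoxy-6-[(E)-3-methylbut-1-en-1-yl]-4H-chromen-4-one
Conditions: BCl3 (8 equiv), pentamethylbenzene (6 equiv), CH2Cl2, −78 to −10 °C; MeOH quench at −78 °C, aq. NaHCO3
Reagents that add atoms: none
Why: Lewis acid ether cleavage with BCl3 removes the chelated peri 5-O-methyl group and both benzyl groups (pentamethylbenzene traps the benzyl cations) but not the unchelated 7-OMe, while boron chelation across O-4/O-5 makes ring A electron-poor and so shields the styrene from electrophiles.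

Step 7
Reactants: 12 2-(2,4-dihydroxyphenyl)-5-hydroxy-3-iodo-7-methoxy-6-[(E)-3-methylbut-1-en-1-yl]-4H-chromen-4-one
Product: 13 5-hydroxy-2-{2-hydroxy-4-[tri(propan-2-yl)silyloxy]phenyl}-3-iodo-7-methoxy-6-[(E)-3-methylbut-1-en-1-yl]-4H-chromen-4-one
Conditions: TIPSCl (1.05 equiv), imidazole, DMF, −20 to 0 °C
Reagents that add atoms: chlorotri(propan-2-yl)silane CC(C)[Si](Cl)(C(C)C)C(C)C
Why: Site-selective silylation: the bulky silyl chloride should take the unhindered and most acidic 4′-OH, because 5-OH is locked in a hydrogen bond to the C-4 carbonyl and 2′-OH is flanked by the 3-iodochromone.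

Step 8
Reactants: 13 5-hydroxy-2-{2-hydroxy-4-[tri(propan-2-yl)silyloxy]phenyl}-3-iodo-7-methoxy-6-[(E)-3-methylbut-1-en-1-yl]-4H-chromen-4-one; 14 isoprene (2-methylbuta-1,3-diene)
Product: 15 (2″S)-5-hydroxy-7-methoxy-6-[(E)-3-methylbut-1-en-1-yl]-2″-(prop-1-en-2-yl)-4′-[tri(propan-2-yl)silyloxy]oxepinoflavone
Conditions: Pd2(dba)3·CHCl3 (5 mol %), BINOL-derived phosphoramidite with a bis(1-phenylethyl)amino group (12 mol %, diol and amine of unlike configuration, enantiomer giving 2″S), Ag2CO3 (1.0 equiv), isoprene (10 equiv), toluene (0.02 mol/L), 50 °C, dark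
Reagents that add atoms: none
Why: Proposed new method: zerovalent palladium should insert into the carbon–iodine bond at C-3 of 13 (the only carbon–halogen bond), the vinylpalladium should add across the unsubstituted vinyl terminus of isoprene (new C-3–CH2 bond) to give a 2-methyl-π-allylpalladium complex, and the 2′-phenoxide formed with Ag2CO3 should attack the allyl terminus next to that CH2 group, forming the aryl O–CH bond and releasing zerovalent palladium. The closest known reaction type is the Larock heteroannulation of 1,3-dienes by ortho-halophenols (a Heck/Tsuji–Trost cascade), which with isoprene gives 2-isopropenyl-2,3-dihydrobenzofurans and has enantioselective variants; here halide and phenol stand in a 1,5- instead of a 1,2-relationship, so the same sequence becomes a [5+2] annulation, which is the untested part. The oxepine closes by 7-exo attack of oxygen on the π-allyl unit (Tsuji–Trost etherification), since closure at the distal CH2 terminus would need a nine-membered ring. The new stereocentre is created in this C–O bond formation and is controlled by the chiral phosphoramidite on palladium, the diastereomeric π-allyl complexes equilibrating by π–σ–π isomerisation through the unsubstituted CH2 terminus before ring closure (Curtin–Hammett control); the sense of induction is not predicted here, so the first run must show which ligand antipode gives S. The step needs insertion at the less hindered alkene of isoprene, ring closure faster than β-hydride elimination to a 3-dienylflavone, and no intermolecular O-allylation: the cis arrangement of C-3 and the 2′-oxygen across C-2=C-3 of ring C, the excess of diene, the 4′-silyl ether and the chelated, non-nucleophilic 5-OH are meant to secure these.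

Step 9
Reactants: 15 (2″S)-5-hydroxy-7-methoxy-6-[(E)-3-methylbut-1-en-1-yl]-2″-(prop-1-en-2-yl)-4′-[tri(propan-2-yl)silyloxy]oxepinoflavone
Product: 16 (2″S)-5-hydroxy-7-methoxy-6-[(E)-3-methylbut-1-en-1-yl]-2″-[2-(triethylsilylperoxy)propan-2-yl]-4′-[tri(propan-2-yl)silyloxy]oxepinoflavone
Conditions: Co(thd)2 (cobalt bis(2,2,6,6-tetramethylheptane-3,5-dionate), 10 mol %), Et3SiH (2 equiv), O2 (1 atm), ClCH2CH2Cl, rt, stopped when 15 is consumed
Reagents that add atoms: dioxygen O=O; triethylsilane CC[SiH](CC)CC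
Why: Mukaiyama–Isayama hydroperoxysilylation: hydrogen-atom transfer from a cobalt hydride to the 1,1-disubstituted alkene gives the tertiary radical, which traps O2 and is silylated, so the peroxide lands on the tertiary carbon without touching the adjacent stereocentre, while the twisted, doubly ortho-flanked 1,2-disubstituted styrene of ring A is expected to be much slower in hydrogen-atom transfer.

Step 10
Reactants: 16 (2″S)-5-hydroxy-7-methoxy-6-[(E)-3-methylbut-1-en-1-yl]-2″-[2-(triethylsilylperoxy)propan-2-yl]-4′-[tri(propan-2-yl)silyloxy]oxepinoflavone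
Product: 17 (2″S)-4′,5-dihydroxy-2″-(2-hydroperoxypropan-2-yl)-7-methoxy-6-[(E)-3-methylbut-1-en-1-yl]oxepinoflavone (CNP0171472.1)
Conditions: TBAF (2.5 equiv), AcOH (2.5 equiv), THF, 0 °C
Reagents that add atoms: none
Why: Fluoride desilylation cleaves the O–Si bonds of the silyl peroxide and of the aryl silyl ether in one operation, and the acetic acid buffer keeps the tertiary hydroperoxide (no α-hydrogen, hence no Kornblum–DeLaMare fragmentation) and the stereocentre untouched.

**Compound list**

1 | 4-bromo-3,5-dimethoxyphenol | COc1cc(O)cc(OC)c1Br | starting material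
2 | 4-bromo-3,5-dimethoxyphenyl acetate | COc1cc(OC(C)=O)cc(OC)c1Br | intermediate
3 | 1-(3-bromo-6-hydroxy-2,4-dimethoxyphenyl)ethan-1-one | CC(=O)c1c(O)cc(OC)c(Br)c1OC | intermediate
4 | 2,4-bis(benzyloxy)benzaldehyde | O=Cc1ccc(OCc2ccccc2)cc1OCc1ccccc1 | starting material
5 | (E)-3-[2,4-bis(benzyloxy)phenyl]-1-(3-bromo-6-hydroxy-2,4-dimethoxyphenyl)prop-2-en-1-one | COc1cc(O)c(C(=O)/C=C/c2ccc(OCc3ccccc3)cc2OCc2ccccc2)c(OC)c1Br | intermediate
6 | 2-[2,4-bis(benzyloxy)phenyl]-6-bromo-5,7-dimethoxychroman-4-one (racemic flavanone) | COc1cc2OC(c3ccc(OCc4ccccc4)cc3OCc3ccccc3)CC(=O)c2c(OC)c1Br | intermediate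
7 | 2-[2,4-bis(benzyloxy)phenyl]-6-bromo-5,7-dimethoxy-4H-chromen-4-one | COc1cc2oc(-c3ccc(OCc4ccccc4)cc3OCc3ccccc3)cc(=O)c2c(OC)c1Br | intermediate
8 | 4,4,5,5-tetramethyl-2-[(E)-3-methylbut-1-en-1-yl]-1,3,2-dioxaborolane | CC(C)/C=C/B1OC(C)(C)C(C)(C)O1 | starting material
9 | 2-[2,4-bis(benzyloxy)phenyl]-5,7-dimethoxy-6-[(E)-3-methylbut-1-en-1-yl]-4H-chromen-4-one | COc1cc2oc(-c3ccc(OCc4ccccc4)cc3OCc3ccccc3)cc(=O)c2c(OC)c1/C=C/C(C)C | intermediate
10 | 3-lithio derivative of 9 (3-lithioflavone) | COc1cc2oc(-c3ccc(OCc4ccccc4)cc3OCc3ccccc3)c([Li])c(=O)c2c(OC)c1/C=C/C(C)C | intermediate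
11 | 2-[2,4-bis(benzyloxy)phenyl]-3-iodo-5,7-dimethoxy-6-[(E)-3-methylbut-1-en-1-yl]-4H-chromen-4-one | COc1cc2oc(-c3ccc(OCc4ccccc4)cc3OCc3ccccc3)c(I)c(=O)c2c(OC)c1/C=C/C(C)C | intermediate
12 | 2-(2,4-dihydroxyphenyl)-5-hydroxy-3-iodo-7-methoxy-6-[(E)-3-methylbut-1-en-1-yl]-4H-chromen-4-one | COc1cc2oc(-c3ccc(O)cc3O)c(I)c(=O)c2c(O)c1/C=C/C(C)C | intermediate
13 | 5-hydroxy-2-{2-hydroxy-4-[tri(propan-2-yl)silyloxy]phenyl}-3-iodo-7-methoxy-6-[(E)-3-methylbut-1-en-1-yl]-4H-chromen-4-one | COc1cc2oc(-c3ccc(O[Si](C(C)C)(C(C)C)C(C)C)cc3O)c(I)c(=O)c2c(O)c1/C=C/C(C)C | intermediate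
14 | isoprene (2-methylbuta-1,3-diene) | C=CC(C)=C | starting material
15 | (2″S)-5-hydroxy-7-methoxy-6-[(E)-3-methylbut-1-en-1-yl]-2″-(prop-1-en-2-yl)-4′-[tri(propan-2-yl)silyloxy]oxepinoflavone | COc1cc2oc3c(c(=O)c2c(O)c1/C=C/C(C)C)C[C@@H](C(C)=C)Oc1cc(O[Si](C(C)C)(C(C)C)C(C)C)ccc1-3 | intermediate
16 | (2″S)-5-hydroxy-7-methoxy-6-[(E)-3-methylbut-1-en-1-yl]-2″-[2-(triethylsilylperoxy)propan-2-yl]-4′-[tri(propan-2-yl)silyloxy]oxepinoflavone | COc1cc2oc3c(c(=O)c2c(O)c1/C=C/C(C)C)C[C@@H](C(C)(C)OO[Si](CC)(CC)CC)Oc1cc(O[Si](C(C)C)(C(C)C)C(C)C)ccc1-3 | intermediate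
17 | (2″S)-4′,5-dihydroxy-2″-(2-hydroperoxypropan-2-yl)-7-methoxy-6-[(E)-3-methylbut-1-en-1-yl]oxepinoflavone (CNP0171472.1) | COc1cc2oc3c(c(=O)c2c(O)c1/C=C/C(C)C)C[C@@H](C(C)(C)OO)Oc1cc(O)ccc1-3 | target

**Step count and risks**

Total steps: 10. Longest linear sequence: 10 steps (1 to 17).

Steps most likely to fail:

1. Step 8 (Proposed new method). What may go wrong: insertion of isoprene with the wrong regiochemistry, β-hydride elimination from the allylpalladium stage instead of ring closure, poor facial discrimination in the C–O bond formation, or loss of enantiopurity by re-ionisation of the allylic aryl ether by zerovalent palladium. The fallback uses known reactions only, sets out from 13 and comes back at 15. Stille coupling of 13 with tributyl(3-methylbut-2-en-1-yl)stannane (Pd2(dba)3, AsPh3, DMF, 60 °C) gives the 3-prenylflavone F1. Shi epoxidation (D-fructose-derived ketone catalyst, Oxone, K2CO3 buffer, MeCN/dimethoxymethane/H2O, 0 °C) should prefer the trisubstituted prenyl alkene over the hindered styrene and give the (R)-epoxide F2. K2CO3 in MeOH lets the 2′-phenoxide open the epoxide at its secondary carbon (7-exo-tet, inversion) to the (S)-tertiary alcohol F3. Burgess dehydration (benzene, 50 °C) toward a methyl group then gives 15.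

2. Step 9. What may go wrong: loss of chemoselectivity by hydrogen-atom transfer to the styrene of ring A, or over-reduction of the peroxide to the tertiary alcohol. The fallback sets out from 7, comes back at 16, and runs the cobalt step before the styrene exists. Lithiation/iodination of 7 (as in step 5) gives the 6-bromo-3-iodoflavone F4. BCl3/pentamethylbenzene gives the triol F5, and TIPSCl/imidazole gives the silyl ether F6. The heteroannulation of step 8 (the carbon–iodine bond reacts, the hindered carbon–bromine bond stays) gives the bromo-oxepinoflavone F7. Co(thd)2/O2/Et3SiH, with only one alkene present, gives the bromo silyl peroxide F8. Suzuki–Miyaura coupling of F8 with 8 (Pd(OAc)2, SPhos, K3PO4, THF/H2O, 40–50 °C; the ether is no longer allylic at this stage) gives 16; survival of the silyl peroxide under these palladium/phosphine conditions is the open point of this fallback.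

3. Step 7. What may go wrong: loss of site selectivity (silylation of O-2′ or double silylation), which would block the nucleophile of the key step. The fallback sets out from 12, comes back at 17, and drops the protecting group. Triol 12 is taken directly into the heteroannulation of step 8 at higher dilution to give the free-phenol oxepinoflavone F9. The cobalt step gives its triethylsilyl peroxide F10, and buffered fluoride as in step 10 gives 17.

**Further compounds**

F1 | step 8 | 5-hydroxy-2-{2-hydroxy-4-[tri(propan-2-yl)silyloxy]phenyl}-7-methoxy-6-[(E)-3-methylbut-1-en-1-yl]-3-(3-methylbut-2-en-1-yl)-4H-chromen-4-one | COc1cc2oc(-c3ccc(O[Si](C(C)C)(C(C)C)C(C)C)cc3O)c(CC=C(C)C)c(=O)c2c(O)c1/C=C/C(C)C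
F2 | step 8 | 3-{[(2R)-3,3-dimethyloxiran-2-yl]methyl}-5-hydroxy-2-{2-hydroxy-4-[tri(propan-2-yl)silyloxy]phenyl}-7-methoxy-6-[(E)-3-methylbut-1-en-1-yl]-4H-chromen-4-one | COc1cc2oc(-c3ccc(O[Si](C(C)C)(C(C)C)C(C)C)cc3O)c(C[C@H]3OC3(C)C)c(=O)c2c(O)c1/C=C/C(C)C
F3 | step 8 | (2″S)-5-hydroxy-2″-(2-hydroxypropan-2-yl)-7-methoxy-6-[(E)-3-methylbut-1-en-1-yl]-4′-[tri(propan-2-yl)silyloxy]oxepinoflavone | COc1cc2oc3c(c(=O)c2c(O)c1/C=C/C(C)C)C[C@@H](C(C)(C)O)Oc1cc(O[Si](C(C)C)(C(C)C)C(C)C)ccc1-3
F4 | step 9 | 2-[2,4-bis(benzyloxy)phenyl]-6-bromo-3-iodo-5,7-dimethoxy-4H-chromen-4-one | COc1cc2oc(-c3ccc(OCc4ccccc4)cc3OCc3ccccc3)c(I)c(=O)c2c(OC)c1Br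
F5 | step 9 | 6-bromo-2-(2,4-dihydroxyphenyl)-5-hydroxy-3-iodo-7-methoxy-4H-chromen-4-one | COc1cc2oc(-c3ccc(O)cc3O)c(I)c(=O)c2c(O)c1Br
F6 | step 9 | 6-bromo-5-hydroxy-2-{2-hydroxy-4-[tri(propan-2-yl)silyloxy]phenyl}-3-iodo-7-methoxy-4H-chromen-4-one | COc1cc2oc(-c3ccc(O[Si](C(C)C)(C(C)C)C(C)C)cc3O)c(I)c(=O)c2c(O)c1Br
F7 | step 9 | (2″S)-6-bromo-5-hydroxy-7-methoxy-2″-(prop-1-en-2-yl)-4′-[tri(propan-2-yl)silyloxy]oxepinoflavone | COc1cc2oc3c(c(=O)c2c(O)c1Br)C[C@@H](C(C)=C)Oc1cc(O[Si](C(C)C)(C(C)C)C(C)C)ccc1-3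
F8 | step 9 | (2″S)-6-bromo-5-hydroxy-7-methoxy-2″-[2-(triethylsilylperoxy)propan-2-yl]-4′-[tri(propan-2-yl)silyloxy]oxepinoflavone | COc1cc2oc3c(c(=O)c2c(O)c1Br)C[C@@H](C(C)(C)OO[Si](CC)(CC)CC)Oc1cc(O[Si](C(C)C)(C(C)C)C(C)C)ccc1-3
F9 | step 7 | (2″S)-4′,5-dihydroxy-7-methoxy-6-[(E)-3-methylbut-1-en-1-yl]-2″-(prop-1-en-2-yl)oxepinoflavone | COc1cc2oc3c(c(=O)c2c(O)c1/C=C/C(C)C)C[C@@H](C(C)=C)Oc1cc(O)ccc1-3
F10 | step 7 | (2″S)-4′,5-dihydroxy-7-methoxy-6-[(E)-3-methylbut-1-en-1-yl]-2″-[2-(triethylsilylperoxy)propan-2-yl]oxepinoflavone | COc1cc2oc3c(c(=O)c2c(O)c1/C=C/C(C)C)C[C@@H](C(C)(C)OO[Si](CC)(CC)CC)Oc1cc(O)ccc1-3
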